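3 questions stand here, and one number meets them.

| flask | substrate | temperature | remark | time |
|---|---|---|---|---|
| north-west | 7.2 mM | 15 °C | run made earlier |  |
| south-east | 15 mM | 37 °C | run made earlier |  |
| grey | 12 mM |  | at 45 °C throughout | 6.0 h |
| violet | 20 mM |  | at 5 °C until 3.0 h, from then on at 45 °C | 6.0 h |

- north-west (time / min: ring / %): 20.0: 43.8; 40.0: 61.9; 60.0: 74.5; 80.0: 78.5; 90.0: 79.3; 120: 83.3
- south-east (time / min: ring / %): 6.00: 60.9; 12.0: 70.1; 20.0: 77.8; 25.0: 81.5; 30.0: 85.3; 40.0: 90.4

(readings scatter by 1 percentage point)

* the flask that ends with the higher amount of ring, in percent of the substrate charged, or "neither" when 2 percentage points or less lies between them (grey / violet / neither)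
* final ring, as a percentage of the substrate charged, in grey
* final ring, as a percentage of the substrate charged, in violet

- the analysis behind the earlier runs scatters by 1 percentage point, standard deviation
- a reading or a percentage of ring counts all its forms, free or not

Take the south-east run and freeze what is nearly constant: the slope of the logarithm of its gap to full conversion. Treat that gap as a pseudo-first-order tail; from its readings I get:

rate = ln(gap at 20.0 min / gap at 40.0 min) / elapsed time = 0.0419 min⁻¹

The two halves of that stretch give 0.0412 min⁻¹ and 0.0426 min⁻¹, but with a scatter of 1 percentage point on a gap of 9.60 % these two readings can't show whether the tail bends, so one rate is my assumption. Now fold in the hot time: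

violet: rate × hot time = 7.54

grey: rate × hot time = 15.1

Call this the release number, the count of tail lifetimes that fit into the hot hours. The flasks run hotter than the south-east run, but the rate was read at 37 °C, so the number is an estimate, not a bound. By this estimate violet, the shorter case, keeps a share 0.0529 % of its gap.

Was one number enough? Not for certain: it assumes one rate, carried from 37 °C to 45 °C, and a ceiling of full conversion, and the readings stop at 90.4 %. My reckoning says both flasks close their gaps, so expect neither to lead.

The forecast says neither, with grey 98 % and violet 97 %: “Both flasks should approach near-complete conversion”.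

The flasks give neither: grey 97.6 %, violet 97.7 %.

    substrate → ring (k = 1.50 × 10⁻⁴ s⁻¹, Ea = 87.0 kJ mol⁻¹)
    2 substrate ⇌ open dimer (K = 670 M⁻¹, k = 0.00230 M⁻¹ s⁻¹, Ea = 57.0 kJ mol⁻¹, ΔH = −26.0 kJ mol⁻¹)
    crystals ⇌ ring, rate k3*(cs3 - [ring]) while solid is left; crystals form when [ring] > cs3 (solubility = 0.330 mM, k = 0.00240 s⁻¹)
    ring ⇌ isomer of the product (K = 1.90, k = 5.90 × 10⁻⁵ s⁻¹, Ea = 96.0 kJ mol⁻¹, ΔH = −14.0 kJ mol⁻¹)
    (constants at 5 °C)

In violet, substrate plus open dimer stood at 34.5 % at 3.00 h and at 0.734 % at 6.00 h. That is 3.85 lifetimes, fewer than the reckoned 7.54. Violet charged with 8.0 mM of substrate has the same hot time, so the same release number. It ends with open dimer at 0.343 %, isomer of the product at 3.72 % and ring at 95.9 %.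

The readings stem from a simulated flask with made-up constants, and the scatter is random.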